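Molar per hour is the unit that serves here: a mean pace of product, set against the ceiling the charges allow, tells how long a flask takes to fill.

| setting | spring | dusk | noon | flask |
|---|---|---|---|---|
| left-handed substrate | 0.034 M | 0.075 M | 0.050 M | 0.050 M |
| right-handed substrate | 0.034 M | 0.075 M | 0.050 M | 0.050 M |
| partner | 0.030 M | 0.030 M | 0.045 M | 0.0300 M |
| free catalyst | 0.50 mM (in portions, 2) | 0.50 mM (in portions, 2) | 0.50 mM (in portions, 2) | 0.50 mM (in portions, 2) |
| impurity | 0.14 mM | 0.14 mM | 0.14 mM | 0.14 mM |
| remark | run made earlier; portions every 1.5 h | run made earlier; portions every 1.5 h | run made earlier; portions every 1.5 h | the portions of free catalyst follow each other after 1.5 h, the first at the start |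
| time |  |  |  | 4.0 h |

| run | time / h | left-handed product / % | right-handed substrate / % |
|---|---|---|---|
| spring | 0.250 | 11.0 | 50.6 |
| spring | 0.417 | 14.2 | 49.5 |
| spring | 0.667 | 17.6 | 48.7 |
| spring | 0.833 | 21.0 | 47.8 |
| spring | 1.33 | 24.6 | 51.1 |
| spring | 2.00 | 35.5 | 48.6 |
| spring | 3.00 | 41.2 | 49.1 |
| dusk | 0.500 | 10.1 | 49.5 |
| dusk | 1.00 | 15.0 | 50.0 |
| dusk | 1.33 | 16.7 | 47.0 |
| dusk | 2.00 | 19.3 | 50.6 |
| dusk | 2.50 | 19.6 | 50.5 |
| dusk | 3.00 | 19.6 | 51.4 |
| noon | 0.250 | 11.1 | 50.0 |
| noon | 0.500 | 17.7 | 48.6 |
| noon | 0.833 | 23.0 | 49.2 |
| noon | 1.50 | 28.8 | 49.4 |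
| noon | 3.00 | 41.8 | 49.4 |

(scatter of a reading: 1 percentage point)

- free catalyst is single-handed; left-handed substrate and right-handed substrate are mirror images of each other, charged as a racemate, each of them at the stated concentration

- concentration of left-handed product at 4.0 h, in M
- concentration of right-handed substrate at 4.0 h, in M
- concentration of partner at 4.0 h, in M

The ceiling comes first. The dusk run, with left-handed substrate in excess, levels off at a reading of 0.0294 M of left-handed product beside 0.030 M of partner, so the two go one to one. In the flask, partner is therefore the limiting reagent, and the ceiling is 0.0300 M.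

The spring run has the same partner and less left-handed substrate than the flask, and it supplies the ladder. Its opening pace of 0.0299 M h⁻¹, carried straight on, covers that ceiling in 1.00 h, sooner than the 1.5 h between portions. But that pace does not last: at 1.33 h spring holds only 0.0167 M. Around the second portion it gains 0.00741 M by 2.00 h. Replacing the whole curve by its mean over 3.00 h gives 0.00934 M h⁻¹, and 3.21 h is then the filling time, the ceiling divided by the mean pace.

The error of the mean shows in the tail. Spring's last hour runs at 0.00388 M h⁻¹, and finishing at that pace takes until 3.51 h, still earlier than 4.0 h. On the slowest rung, right-handed substrate ends the three runs at 49.1%, 51.4% and 49.4%, with no drift the scatter can show.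

This reckoning therefore puts left-handed product at the ceiling, 0.0300 M, and right-handed substrate at the charge it shares with the left-handed substrate, 0.050 M; it gives no figure for the last partner. The forecast, expecting a second phase that “nearly exhausts partner”, says 0.0294 M of left-handed product, 0.0495 M of right-handed substrate and 2.000 × 10⁻⁴ M of partner.

The flask gives 0.0295 M of left-handed product, 0.0495 M of right-handed substrate and 9.00 × 10⁻⁵ M of partner.

    free catalyst + left-handed substrate ⇌ catalyst intermediate A (K = 118 L mol⁻¹, k = 878 L mol⁻¹ min⁻¹)
    free catalyst + right-handed substrate ⇌ catalyst intermediate B (K = 14.7 L mol⁻¹, k = 798 L mol⁻¹ min⁻¹)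
    partner + catalyst intermediate A → free catalyst + left-handed product (k = 290 L mol⁻¹ min⁻¹)
    partner + catalyst intermediate B → free catalyst + right-handed product (k = 15.3 L mol⁻¹ min⁻¹)
    free catalyst + impurity → spent catalyst A (k = 8900 L mol⁻¹ min⁻¹)
    free catalyst ⇌ dormant form (K = 31.0, k = 0.0171 min⁻¹)
    free catalyst → spent catalyst B (k = 0.0177 min⁻¹)

The forecast's partner stands 2.22 times above the flask's. Against the filling time of 3.21 h, the flask already holds 0.0276 M of product at 2.00 h. The neighbouring flask with 0.12 M of partner has left-handed substrate as its smaller charge, so its ceiling is 0.0500 M. The noon run's mean pace of 0.0139 M h⁻¹ gives a filling time of 3.59 h, shorter than 4.0 h. That neighbour ends with 0.0499 M of left-handed product, 0.13% of its left-handed substrate left, and right-handed substrate down to 0.0424 M.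

The earlier runs and the new flask are calculated for substances that don't exist; the scatter is artificial.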